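**Retrosynthetic overview**
- Target ⇐ hydrogenolysis of its deca-O-benzyl ether; the oxolane is closed last, by SN1 cycloetherification of a 1,4-diol (new aryl trans to its neighbour).
- Diol ⇐ lactol + aryl Grignard; lactone C-3 ⇐ enolate α-arylation, then kinetic protonation anti to the C-4 substituent (3,4-cis).
- Lactone ⇐ hydroboration/oxidative lactonisation of an anti homoallylic alcohol; that alcohol ⇐ key step, catalytic asymmetric carbonyl allylation joining the bis(dihydrobenzofuran) allylboronate with 4-(benzyloxy)benzaldehyde.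
- Each dihydrobenzofuran ⇐ enantioselective dirhodium-carbene C–H insertion of a diaryldiazomethane into an ortho ArCH2–O ether, then acid epimerisation to trans; the two units are joined by aryllithium addition to an aldehyde.
- Ring order: lower dihydrobenzofuran (unit Q) → central dihydrobenzofuran (unit W) → oxolane.

Assumption: the SMILES as written (including the 7-hydroxy-2,3-dihydrobenzofuran-5-yl unit) defines the target; in steps 7 and 19 each chiral catalyst enantiomer is quoted by analogy with its usual sense of induction and would be swapped for its mirror image if that sense proved reversed on these substrates.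

Abbreviations: BnO = benzyloxy; Ar1 = 4-(benzyloxy)phenyl; Ar2 = 3,5-bis(benzyloxy)phenyl; PBB = 4-(benzyloxy)benzyl; DHB = 2,3-dihydro-1-benzofuran; Q = (2R,3R)-7-BnO-2-Ar1-3-Ar2-DHB-5-yl; W = (2S,3S)-6-BnO-2-Ar1-3-Q-DHB-4-yl; (R)-TRIP = (R)-3,3'-bis(2,4,6-triisopropylphenyl)-1,1'-binaphthyl-2,2'-diyl hydrogen phosphate.

**Step 1**
Reactants: 1 2,3-dihydroxybenzaldehyde
Product: 2 3-(benzyloxy)-2-hydroxybenzaldehyde
Conditions: NaH (2.2 equiv), DMSO, rt; BnBr (1.0 equiv), rt; aq. work-up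
Reagents that add atoms: benzyl bromide, BrCc1ccccc1
Why: Williamson etherification of the catechol dianion; the 3-phenoxide, not conjugated to or chelated by the formyl group, is the more nucleophilic oxygen.

**Step 2**
Reactants: 2 3-(benzyloxy)-2-hydroxybenzaldehyde
Product: 3 3-(benzyloxy)-5-bromo-2-hydroxybenzaldehyde
Conditions: NBS (1.05 equiv), MeCN, 0 °C → rt
Reagents that add atoms: N-bromosuccinimide, O=C1CCC(=O)N1Br
Why: electrophilic aromatic bromination goes para to the free phenol, the only strongly activated open position.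

**Step 3**
Reactants: 3 3-(benzyloxy)-5-bromo-2-hydroxybenzaldehyde; 4 4-(benzyloxy)benzyl chloride
Product: 5 3-BnO-5-bromo-2-(PBB-O)benzaldehyde
Conditions: K2CO3, KI (cat.), DMF, 60 °C
Reagents that add atoms: none
Why: Williamson etherification of the remaining phenol installs the ArCH2–O ether whose CH2 becomes C-2 of unit Q.

**Step 4**
Reactants: 5 3-BnO-5-bromo-2-(PBB-O)benzaldehyde; 6 1-bromo-3,5-bis(benzyloxy)benzene
Product: 8 [3-BnO-5-bromo-2-(PBB-O)phenyl](Ar2)methanol (racemic), via aryllithium 7 (not isolated)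
Conditions: 6, n-BuLi, THF, −78 °C; then 5, −78 °C; H2O
Reagents that add atoms: none
Why: bromine–lithium exchange then 1,2-addition of the aryllithium to the aldehyde, which outruns exchange with the aryl bromide of 5; the carbinol centre is removed in step 5.

**Step 5**
Reactants: 8 [3-BnO-5-bromo-2-(PBB-O)phenyl](Ar2)methanol
Product: 9 [3-BnO-5-bromo-2-(PBB-O)phenyl](Ar2)methanone
Conditions: Dess–Martin periodinane, CH2Cl2, rt
Reagents that add atoms: none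
Why: Dess–Martin oxidation of a benzhydrol to the benzophenone under neutral conditions.

**Step 6**
Reactants: 9 [3-BnO-5-bromo-2-(PBB-O)phenyl](Ar2)methanone
Product: 10 hydrazone of ketone 9 (E/Z mixture)
Conditions: N2H4·H2O, AcOH (cat.), EtOH, 80 °C
Reagents that add atoms: hydrazine, NN
Why: condensation of the diaryl ketone with hydrazine gives the N-unsubstituted hydrazone, precursor of a donor/donor diazo compound.

**Step 7**
Reactants: 10 hydrazone of ketone 9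
Product: 12 (2S,3R)-7-BnO-5-bromo-2-Ar1-3-Ar2-DHB (cis), via diazo compound 11 (not isolated)
Conditions: MnO2, CH2Cl2, 0 °C; filter; Rh2(R-PTAD)4 (1 mol %), CH2Cl2, 0 °C → rt
Reagents that add atoms: none
Why: MnO2 dehydrogenates the hydrazone to the diaryldiazomethane, and the dirhodium carbene undergoes enantioselective intramolecular 1,5 C–H insertion into the OCH2Ar1 group; the chiral carboxylate ligands set C-3 (R) and the concerted insertion places the aryl groups cis.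

**Step 8**
Reactants: 12 (2S,3R)-7-BnO-5-bromo-2-Ar1-3-Ar2-DHB
Product: 13 (2R,3R)-7-BnO-5-bromo-2-Ar1-3-Ar2-DHB (trans; Q–Br)
Conditions: CF3CO2H (2 equiv), CH2Cl2, 0 °C
Reagents that add atoms: none
Why: acid-mediated epimerisation; reversible ionisation of the C2–O bond to a 4-alkoxybenzyl cation and re-closure gives the thermodynamically favoured trans isomer while C-3 is untouched.

**Step 9**
Reactants: 14 2-bromo-4,6-dimethoxybenzaldehyde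
Product: 15 2-bromo-4,6-dihydroxybenzaldehyde
Conditions: BBr3 (3 equiv), CH2Cl2, −78 °C → rt; H2O
Reagents that add atoms: none
Why: Lewis acid cleavage of both aryl methyl ethers (BBr3 demethylation).

**Step 10**
Reactants: 15 2-bromo-4,6-dihydroxybenzaldehyde
Product: 16 4-(benzyloxy)-2-bromo-6-hydroxybenzaldehyde
Conditions: BnBr (1.05 equiv), KHCO3, MeCN, 60 °C
Reagents that add atoms: benzyl bromide, BrCc1ccccc1
Why: regioselective Williamson etherification; the 4-OH para to the formyl group is more acidic and is not tied up in the hydrogen bond that deactivates the 6-OH.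

**Step 11**
Reactants: 16 4-(benzyloxy)-2-bromo-6-hydroxybenzaldehyde; 4 4-(benzyloxy)benzyl chloride
Product: 17 4-BnO-2-bromo-6-(PBB-O)benzaldehyde
Conditions: K2CO3, KI (cat.), DMF, 60 °C
Reagents that add atoms: none
Why: Williamson etherification of the hydrogen-bonded phenol installs the ArCH2–O ether that becomes C-2 of the central dihydrobenzofuran.

**Step 12**
Reactants: 13 (2R,3R)-7-BnO-5-bromo-2-Ar1-3-Ar2-DHB; 17 4-BnO-2-bromo-6-(PBB-O)benzaldehyde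
Product: 19 [4-BnO-2-bromo-6-(PBB-O)phenyl](Q)methanol (carbinol epimers), via aryllithium 18 (not isolated)
Conditions: 13, n-BuLi, THF, −78 °C; then 17, −78 °C; H2O
Reagents that add atoms: none
Why: bromine–lithium exchange on 13 and 1,2-addition to the aldehyde joins unit Q to ring C; the carbinol configuration is irrelevant because it is oxidised next.

**Step 13**
Reactants: 19 [4-BnO-2-bromo-6-(PBB-O)phenyl](Q)methanol
Product: 20 [4-BnO-2-bromo-6-(PBB-O)phenyl](Q)methanone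
Conditions: Dess–Martin periodinane, CH2Cl2, rt
Reagents that add atoms: none
Why: Dess–Martin oxidation of the diarylmethanol to the diaryl ketone without acid or base.

**Step 14**
Reactants: 20 [4-BnO-2-bromo-6-(PBB-O)phenyl](Q)methanone
Product: 21 hydrazone of ketone 20 (E/Z mixture)
Conditions: N2H4·H2O, AcOH (cat.), n-BuOH, 110 °C (sealed)
Reagents that add atoms: hydrazine, NN
Why: hydrazone condensation, run under forcing conditions because the ketone carries two ortho substituents.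

**Step 15**
Reactants: 21 hydrazone of ketone 20
Product: 23 (2R,3S)-6-BnO-4-bromo-2-Ar1-3-Q-DHB (cis), via diazo compound 22 (not isolated)
Conditions: MnO2, CH2Cl2, 0 °C; filter; Rh2(PTAD)4 (2 mol %, whichever enantiomer leads to the 3S configuration), CH2Cl2, 0 °C → rt
Reagents that add atoms: none
Why: mechanism as in step 7; carbene 1,5 C–H insertion into the OCH2Ar1 group of ring C gives the cis-dihydrobenzofuran with C-3 (S) under catalyst control, the remote unit Q exerting no bias.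

**Step 16**
Reactants: 23 (2R,3S)-6-BnO-4-bromo-2-Ar1-3-Q-DHB
Product: 24 (2S,3S)-6-BnO-4-bromo-2-Ar1-3-Q-DHB (trans; W–Br)
Conditions: CF3CO2H (2 equiv), CH2Cl2, 0 °C
Reagents that add atoms: none
Why: acid-mediated C-2 epimerisation through the 4-alkoxybenzyl cation gives the trans isomer; C-3 and the already trans unit Q are unchanged.

**Step 17**
Reactants: 24 (2S,3S)-6-BnO-4-bromo-2-Ar1-3-Q-DHB; 25 acrolein
Product: 27 1-W-prop-2-en-1-ol (carbinol epimers), via aryllithium 26 (not isolated)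
Conditions: 24, n-BuLi, THF, −78 °C; then acrolein, −78 °C; H2O
Reagents that add atoms: none
Why: bromine–lithium exchange and 1,2-addition of the aryllithium to acrolein; the carbinol centre disappears in step 18.

**Step 18**
Reactants: 27 1-W-prop-2-en-1-ol
Product: 28 2-[(2E)-3-W-prop-2-en-1-yl]-4,4,5,5-tetramethyl-1,3,2-dioxaborolane
Conditions: B2pin2, Pd(MeCN)4(BF4)2 (5 mol %), DMSO–MeOH, 50 °C
Reagents that add atoms: bis(pinacolato)diboron, CC1(C)OB(OC1(C)C)B1OC(C)(C)C(C)(C)O1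
Why: palladium-catalysed allylic C–O borylation through an η3-allyl intermediate delivers boron to the unsubstituted terminus, giving the linear (E)-allylboronate.

**Step 19**
Reactants: 28 2-[(2E)-3-W-prop-2-en-1-yl]-4,4,5,5-tetramethyl-1,3,2-dioxaborolane; 29 4-(benzyloxy)benzaldehyde
Product: 30 (1R,2S)-1-Ar1-2-W-but-3-en-1-ol
Conditions: (R)-TRIP (5 mol %), 4 Å MS, toluene, −30 °C; then H2O
Reagents that add atoms: none
Why: chiral phosphoric acid-catalysed allylboration (carbonyl allylation); the closed chair transition state of the (E)-boronate gives the anti adduct and the (R)-acid selects the aldehyde face, setting C-1 (R) and C-2 (S).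

**Step 20**
Reactants: 30 (1R,2S)-1-Ar1-2-W-but-3-en-1-ol
Product: 32 (1R,2S)-1-Ar1-2-W-butane-1,4-diol, via B-alkyl-9-BBN borane 31 (not isolated)
Conditions: 9-BBN, THF, 0 °C → rt; then NaOH, H2O2, 0 °C
Reagents that add atoms: hydrogen peroxide, OO
Why: anti-Markovnikov hydroboration–oxidation of the terminal alkene gives the primary alcohol without touching a stereocentre.

**Step 21**
Reactants: 32 (1R,2S)-1-Ar1-2-W-butane-1,4-diol
Product: 34 (4S,5R)-5-Ar1-4-W-oxolan-2-one, via lactol 33 (not isolated)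
Conditions: TEMPO (20 mol %), PhI(OAc)2 (2.5 equiv), CH2Cl2, rt
Reagents that add atoms: none
Why: TEMPO-mediated oxidation takes the primary alcohol to the aldehyde, which closes to the lactol and is oxidised on to the γ-lactone (oxidative lactonisation).

**Step 22**
Reactants: 34 (4S,5R)-5-Ar1-4-W-oxolan-2-one; 6 1-bromo-3,5-bis(benzyloxy)benzene
Product: 35 (3S,4S,5R)-3-Ar2-5-Ar1-4-W-oxolan-2-one (3,4-trans major; C-3 epimers carried on)
Conditions: LiN(SiMe3)2, Pd(dba)2 (5 mol %), P(t-Bu)3 (10 mol %), toluene, rt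
Reagents that add atoms: none
Why: palladium-catalysed α-arylation of the lactone lithium enolate; C-3 settles mainly trans to C-4, which is immaterial because C-3 is reset in step 23.

**Step 23**
Reactants: 35 (3S,4S,5R)-3-Ar2-5-Ar1-4-W-oxolan-2-one
Product: 37 (3R,4S,5R)-3-Ar2-5-Ar1-4-W-oxolan-2-one (3,4-cis), via lithium enolate 36 (not isolated)
Conditions: LiN(i-Pr)2, THF, −78 °C; then 2,6-di-tert-butyl-4-methylphenol, −78 °C; H2O
Reagents that add atoms: none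
Why: kinetic protonation of the planar α-aryl lactone enolate by a hindered phenol from the face anti to the bulky C-4 substituent W gives the contra-thermodynamic 3,4-cis lactone (C-3 R).

**Step 24**
Reactants: 37 (3R,4S,5R)-3-Ar2-5-Ar1-4-W-oxolan-2-one
Product: 38 (3R,4S,5R)-3-Ar2-5-Ar1-4-W-oxolan-2-ol (anomers)
Conditions: i-Bu2AlH (1.2 equiv), CH2Cl2, −78 °C; aq. potassium sodium tartrate
Reagents that add atoms: none
Why: partial hydride reduction of the lactone stops at the aluminium hemiacetal at −78 °C, giving the lactol without enolising C-3.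

**Step 25**
Reactants: 38 (3R,4S,5R)-3-Ar2-5-Ar1-4-W-oxolan-2-ol; 39 4-(benzyloxy)phenylmagnesium bromide
Product: 40 (1R,2S,3R)-3-Ar2-1,4-bis(Ar1)-2-W-butane-1,4-diol (C-4 epimers)
Conditions: 39 (4 equiv), THF, −20 → 0 °C; H2O
Reagents that add atoms: none
Why: Grignard addition to the open hydroxy-aldehyde form of the lactol gives the 1,4-diol; the new C-4 carbinol is a mixture that is erased in step 26.

**Step 26**
Reactants: 40 (1R,2S,3R)-3-Ar2-1,4-bis(Ar1)-2-W-butane-1,4-diol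
Product: 42 (2R,3S,4R,5S)-4-Ar2-2,5-bis(Ar1)-3-W-oxolane (deca-O-benzyl target), via benzylic mesylate 41 (not isolated)
Conditions: MsCl, Et3N, CH2Cl2, −20 → 0 °C
Reagents that add atoms: none
Why: SN1 cycloetherification; the less hindered C-4 hydroxyl is mesylated, ionises to the 4-benzyloxybenzyl cation and is captured by the C-1 hydroxyl with the new aryl trans to the adjacent Ar2 group (C-5 S), under basic conditions that leave the other benzylic ethers alone.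

**Step 27**
Reactants: 42 (2R,3S,4R,5S)-4-Ar2-2,5-bis(Ar1)-3-W-oxolane
Product: 43 target (structure of the given SMILES)
Conditions: H2 (1 atm), Pd(OH)2/C, THF–MeOH, rt
Reagents that add atoms: none
Why: catalytic hydrogenolysis of all ten aryl benzyl ethers; the cyclic benzylic ethers of the dihydrobenzofuran and oxolane rings are cleaved much more slowly and no stereocentre is affected.

**Compound list**

1 | 2,3-dihydroxybenzaldehyde | O=Cc1cccc(O)c1O | starting material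
2 | 3-(benzyloxy)-2-hydroxybenzaldehyde | O=Cc1cccc(OCc2ccccc2)c1O | intermediate
3 | 3-(benzyloxy)-5-bromo-2-hydroxybenzaldehyde | O=Cc1cc(Br)cc(OCc2ccccc2)c1O | intermediate
4 | 4-(benzyloxy)benzyl chloride | ClCc1ccc(OCc2ccccc2)cc1 | starting material
5 | 3-(benzyloxy)-2-{[4-(benzyloxy)benzyl]oxy}-5-bromobenzaldehyde | O=Cc1cc(Br)cc(OCc9ccccc9)c1OCc8ccc(OCc9ccccc9)cc8 | intermediate
6 | 1-bromo-3,5-bis(benzyloxy)benzene | Brc1cc(OCc2ccccc2)cc(OCc2ccccc2)c1 | starting material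
7 | [3,5-bis(benzyloxy)phenyl]lithium | [Li]c1cc(OCc2ccccc2)cc(OCc2ccccc2)c1 | intermediate (not isolated)
8 | [3-BnO-5-bromo-2-(PBB-O)phenyl](Ar2)methanol, racemic | OC(c1cc(OCc2ccccc2)cc(OCc2ccccc2)c1)c1cc(Br)cc(OCc2ccccc2)c1OCc1ccc(OCc2ccccc2)cc1 | intermediate
9 | [3-BnO-5-bromo-2-(PBB-O)phenyl](Ar2)methanone | O=C(c1cc(OCc2ccccc2)cc(OCc2ccccc2)c1)c1cc(Br)cc(OCc2ccccc2)c1OCc1ccc(OCc2ccccc2)cc1 | intermediate
10 | hydrazone of 9 | NN=C(c1cc(OCc2ccccc2)cc(OCc2ccccc2)c1)c1cc(Br)cc(OCc2ccccc2)c1OCc1ccc(OCc2ccccc2)cc1 | intermediate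
11 | [3-BnO-5-bromo-2-(PBB-O)phenyl](Ar2)diazomethane | [N-]=[N+]=C(c1cc(OCc2ccccc2)cc(OCc2ccccc2)c1)c1cc(Br)cc(OCc2ccccc2)c1OCc1ccc(OCc2ccccc2)cc1 | intermediate (not isolated)
12 | (2S,3R)-7-BnO-5-bromo-2-Ar1-3-Ar2-DHB (cis) | Brc1cc(OCc9ccccc9)c2c(c1)[C@@H](c7cc(OCc9ccccc9)cc(OCc9ccccc9)c7)[C@@H](c7ccc(OCc9ccccc9)cc7)O2 | intermediate
13 | (2R,3R)-7-BnO-5-bromo-2-Ar1-3-Ar2-DHB (trans, Q–Br) | Brc1cc(OCc9ccccc9)c2c(c1)[C@@H](c7cc(OCc9ccccc9)cc(OCc9ccccc9)c7)[C@H](c7ccc(OCc9ccccc9)cc7)O2 | intermediate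
14 | 2-bromo-4,6-dimethoxybenzaldehyde | COc1cc(Br)c(C=O)c(OC)c1 | starting material
15 | 2-bromo-4,6-dihydroxybenzaldehyde | O=Cc1c(Br)cc(O)cc1O | intermediate
16 | 4-(benzyloxy)-2-bromo-6-hydroxybenzaldehyde | O=Cc1c(Br)cc(OCc2ccccc2)cc1O | intermediate
17 | 4-(benzyloxy)-2-bromo-6-{[4-(benzyloxy)benzyl]oxy}benzaldehyde | O=Cc1c(Br)cc(OCc2ccccc2)cc1OCc1ccc(OCc2ccccc2)cc1 | intermediate
18 | Q–Li | [Li]c1cc(OCc9ccccc9)c2c(c1)[C@@H](c7cc(OCc9ccccc9)cc(OCc9ccccc9)c7)[C@H](c7ccc(OCc9ccccc9)cc7)O2 | intermediate (not isolated)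
19 | [4-BnO-2-bromo-6-(PBB-O)phenyl](Q)methanol, carbinol epimers | OC(c1c(Br)cc(OCc9ccccc9)cc1OCc8ccc(OCc9ccccc9)cc8)c1cc(OCc9ccccc9)c2c(c1)[C@@H](c7cc(OCc9ccccc9)cc(OCc9ccccc9)c7)[C@H](c7ccc(OCc9ccccc9)cc7)O2 | intermediate
20 | [4-BnO-2-bromo-6-(PBB-O)phenyl](Q)methanone | O=C(c1c(Br)cc(OCc9ccccc9)cc1OCc8ccc(OCc9ccccc9)cc8)c1cc(OCc9ccccc9)c2c(c1)[C@@H](c7cc(OCc9ccccc9)cc(OCc9ccccc9)c7)[C@H](c7ccc(OCc9ccccc9)cc7)O2 | intermediate
21 | hydrazone of 20 | NN=C(c1c(Br)cc(OCc9ccccc9)cc1OCc8ccc(OCc9ccccc9)cc8)c1cc(OCc9ccccc9)c2c(c1)[C@@H](c7cc(OCc9ccccc9)cc(OCc9ccccc9)c7)[C@H](c7ccc(OCc9ccccc9)cc7)O2 | intermediate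
22 | [4-BnO-2-bromo-6-(PBB-O)phenyl](Q)diazomethane | [N-]=[N+]=C(c1c(Br)cc(OCc9ccccc9)cc1OCc8ccc(OCc9ccccc9)cc8)c1cc(OCc9ccccc9)c2c(c1)[C@@H](c7cc(OCc9ccccc9)cc(OCc9ccccc9)c7)[C@H](c7ccc(OCc9ccccc9)cc7)O2 | intermediate (not isolated)
23 | (2R,3S)-6-BnO-4-bromo-2-Ar1-3-Q-DHB (cis) | c9ccccc9COc1ccc([C@@H]2Oc3cc(OCc9ccccc9)cc(Br)c3[C@@H]2c2cc(OCc9ccccc9)c3c(c2)[C@@H](c7cc(OCc9ccccc9)cc(OCc9ccccc9)c7)[C@H](c7ccc(OCc9ccccc9)cc7)O3)cc1 | intermediate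
24 | (2S,3S)-6-BnO-4-bromo-2-Ar1-3-Q-DHB (trans, W–Br) | c9ccccc9COc1ccc([C@H]2Oc3cc(OCc9ccccc9)cc(Br)c3[C@@H]2c2cc(OCc9ccccc9)c3c(c2)[C@@H](c7cc(OCc9ccccc9)cc(OCc9ccccc9)c7)[C@H](c7ccc(OCc9ccccc9)cc7)O3)cc1 | intermediate
25 | acrolein | C=CC=O | starting material
26 | W–Li | c9ccccc9COc1ccc([C@H]2Oc3cc(OCc9ccccc9)cc([Li])c3[C@@H]2c2cc(OCc9ccccc9)c3c(c2)[C@@H](c7cc(OCc9ccccc9)cc(OCc9ccccc9)c7)[C@H](c7ccc(OCc9ccccc9)cc7)O3)cc1 | intermediate (not isolated)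
27 | 1-W-prop-2-en-1-ol, carbinol epimers | c9ccccc9COc1ccc([C@H]2Oc3cc(OCc9ccccc9)cc(C(O)C=C)c3[C@@H]2c2cc(OCc9ccccc9)c3c(c2)[C@@H](c7cc(OCc9ccccc9)cc(OCc9ccccc9)c7)[C@H](c7ccc(OCc9ccccc9)cc7)O3)cc1 | intermediate
28 | 2-[(2E)-3-W-prop-2-en-1-yl]-4,4,5,5-tetramethyl-1,3,2-dioxaborolane | c9ccccc9COc1ccc([C@H]2Oc3cc(OCc9ccccc9)cc(/C=C/CB4OC(C)(C)C(C)(C)O4)c3[C@@H]2c2cc(OCc9ccccc9)c3c(c2)[C@@H](c7cc(OCc9ccccc9)cc(OCc9ccccc9)c7)[C@H](c7ccc(OCc9ccccc9)cc7)O3)cc1 | intermediate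
29 | 4-(benzyloxy)benzaldehyde | O=Cc1ccc(OCc2ccccc2)cc1 | starting material
30 | (1R,2S)-1-Ar1-2-W-but-3-en-1-ol | c9ccccc9COc1ccc([C@H]2Oc3cc(OCc9ccccc9)cc([C@@H]([C@@H](O)c7ccc(OCc9ccccc9)cc7)C=C)c3[C@@H]2c2cc(OCc9ccccc9)c3c(c2)[C@@H](c7cc(OCc9ccccc9)cc(OCc9ccccc9)c7)[C@H](c7ccc(OCc9ccccc9)cc7)O3)cc1 | intermediate
31 | 9-[(3S,4R)-4-hydroxy-4-Ar1-3-W-butyl]-9-borabicyclo[3.3.1]nonane | c9ccccc9COc1ccc([C@H]2Oc3cc(OCc9ccccc9)cc([C@@H]([C@@H](O)c7ccc(OCc9ccccc9)cc7)CCB4C5CCCC4CCC5)c3[C@@H]2c2cc(OCc9ccccc9)c3c(c2)[C@@H](c7cc(OCc9ccccc9)cc(OCc9ccccc9)c7)[C@H](c7ccc(OCc9ccccc9)cc7)O3)cc1 | intermediate (not isolated)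
32 | (1R,2S)-1-Ar1-2-W-butane-1,4-diol | c9ccccc9COc1ccc([C@H]2Oc3cc(OCc9ccccc9)cc([C@@H]([C@@H](O)c7ccc(OCc9ccccc9)cc7)CCO)c3[C@@H]2c2cc(OCc9ccccc9)c3c(c2)[C@@H](c7cc(OCc9ccccc9)cc(OCc9ccccc9)c7)[C@H](c7ccc(OCc9ccccc9)cc7)O3)cc1 | intermediate
33 | (4S,5R)-5-Ar1-4-W-oxolan-2-ol, anomers | c9ccccc9COc1ccc([C@H]2Oc3cc(OCc9ccccc9)cc([C@@H]4CC(O)O[C@H]4c7ccc(OCc9ccccc9)cc7)c3[C@@H]2c2cc(OCc9ccccc9)c3c(c2)[C@@H](c7cc(OCc9ccccc9)cc(OCc9ccccc9)c7)[C@H](c7ccc(OCc9ccccc9)cc7)O3)cc1 | intermediate (not isolated)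
34 | (4S,5R)-5-Ar1-4-W-oxolan-2-one | c9ccccc9COc1ccc([C@H]2Oc3cc(OCc9ccccc9)cc([C@@H]4CC(=O)O[C@H]4c7ccc(OCc9ccccc9)cc7)c3[C@@H]2c2cc(OCc9ccccc9)c3c(c2)[C@@H](c7cc(OCc9ccccc9)cc(OCc9ccccc9)c7)[C@H](c7ccc(OCc9ccccc9)cc7)O3)cc1 | intermediate
35 | (3S,4S,5R)-3-Ar2-5-Ar1-4-W-oxolan-2-one (3,4-trans) | c9ccccc9COc1ccc([C@H]2Oc3cc(OCc9ccccc9)cc([C@@H]4[C@@H](c7cc(OCc9ccccc9)cc(OCc9ccccc9)c7)C(=O)O[C@H]4c7ccc(OCc9ccccc9)cc7)c3[C@@H]2c2cc(OCc9ccccc9)c3c(c2)[C@@H](c7cc(OCc9ccccc9)cc(OCc9ccccc9)c7)[C@H](c7ccc(OCc9ccccc9)cc7)O3)cc1 | intermediate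
36 | lithium (4R,5R)-3-Ar2-5-Ar1-4-W-4,5-dihydrofuran-2-olate | c9ccccc9COc1ccc([C@H]2Oc3cc(OCc9ccccc9)cc([C@@H]4C(c7cc(OCc9ccccc9)cc(OCc9ccccc9)c7)=C(O[Li])O[C@H]4c7ccc(OCc9ccccc9)cc7)c3[C@@H]2c2cc(OCc9ccccc9)c3c(c2)[C@@H](c7cc(OCc9ccccc9)cc(OCc9ccccc9)c7)[C@H](c7ccc(OCc9ccccc9)cc7)O3)cc1 | intermediate (not isolated)
37 | (3R,4S,5R)-3-Ar2-5-Ar1-4-W-oxolan-2-one (3,4-cis) | c9ccccc9COc1ccc([C@H]2Oc3cc(OCc9ccccc9)cc([C@@H]4[C@H](c7cc(OCc9ccccc9)cc(OCc9ccccc9)c7)C(=O)O[C@H]4c7ccc(OCc9ccccc9)cc7)c3[C@@H]2c2cc(OCc9ccccc9)c3c(c2)[C@@H](c7cc(OCc9ccccc9)cc(OCc9ccccc9)c7)[C@H](c7ccc(OCc9ccccc9)cc7)O3)cc1 | intermediate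
38 | (3R,4S,5R)-3-Ar2-5-Ar1-4-W-oxolan-2-ol, anomers | c9ccccc9COc1ccc([C@H]2Oc3cc(OCc9ccccc9)cc([C@@H]4[C@H](c7cc(OCc9ccccc9)cc(OCc9ccccc9)c7)C(O)O[C@H]4c7ccc(OCc9ccccc9)cc7)c3[C@@H]2c2cc(OCc9ccccc9)c3c(c2)[C@@H](c7cc(OCc9ccccc9)cc(OCc9ccccc9)c7)[C@H](c7ccc(OCc9ccccc9)cc7)O3)cc1 | intermediate
39 | 4-(benzyloxy)phenylmagnesium bromide | Br[Mg]c1ccc(OCc2ccccc2)cc1 | starting material
40 | (1R,2S,3R)-3-Ar2-1,4-bis(Ar1)-2-W-butane-1,4-diol, C-4 epimers | c9ccccc9COc1ccc([C@H]2Oc3cc(OCc9ccccc9)cc([C@@H]([C@@H](O)c7ccc(OCc9ccccc9)cc7)[C@H](c7cc(OCc9ccccc9)cc(OCc9ccccc9)c7)C(O)c7ccc(OCc9ccccc9)cc7)c3[C@@H]2c2cc(OCc9ccccc9)c3c(c2)[C@@H](c7cc(OCc9ccccc9)cc(OCc9ccccc9)c7)[C@H](c7ccc(OCc9ccccc9)cc7)O3)cc1 | intermediate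
41 | C-4 methanesulfonate of diol 40 | c9ccccc9COc1ccc([C@H]2Oc3cc(OCc9ccccc9)cc([C@@H]([C@@H](O)c7ccc(OCc9ccccc9)cc7)[C@H](c7cc(OCc9ccccc9)cc(OCc9ccccc9)c7)C(OS(C)(=O)=O)c7ccc(OCc9ccccc9)cc7)c3[C@@H]2c2cc(OCc9ccccc9)c3c(c2)[C@@H](c7cc(OCc9ccccc9)cc(OCc9ccccc9)c7)[C@H](c7ccc(OCc9ccccc9)cc7)O3)cc1 | intermediate (not isolated)
42 | (2R,3S,4R,5S)-4-Ar2-2,5-bis(Ar1)-3-W-oxolane (deca-O-benzyl target) | c9ccccc9COc1ccc([C@H]2Oc3cc(OCc9ccccc9)cc([C@@H]4[C@H](c7cc(OCc9ccccc9)cc(OCc9ccccc9)c7)[C@@H](c7ccc(OCc9ccccc9)cc7)O[C@H]4c7ccc(OCc9ccccc9)cc7)c3[C@@H]2c2cc(OCc9ccccc9)c3c(c2)[C@@H](c7cc(OCc9ccccc9)cc(OCc9ccccc9)c7)[C@H](c7ccc(OCc9ccccc9)cc7)O3)cc1 | intermediate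
43 | (2S,3S)-6-hydroxy-2-(4-hydroxyphenyl)-3-[(2R,3R)-3-(3,5-dihydroxyphenyl)-7-hydroxy-2-(4-hydroxyphenyl)-DHB-5-yl]-4-[(2R,3S,4R,5S)-4-(3,5-dihydroxyphenyl)-2,5-bis(4-hydroxyphenyl)oxolan-3-yl]-DHB | Oc1ccc([C@H]2Oc3cc(O)cc([C@@H]4[C@H](c5cc(O)cc(O)c5)[C@@H](c5ccc(O)cc5)O[C@H]4c4ccc(O)cc4)c3[C@@H]2c2cc(O)c3c(c2)[C@@H](c2cc(O)cc(O)c2)[C@H](c2ccc(O)cc2)O3)cc1 | target

**Summary**

Total step count: 27. Longest linear sequence: 24 steps (steps 1–8, then 12–27, from 2,3-dihydroxybenzaldehyde); the ring C aldehyde 17 is made in a 3-step side branch (steps 9–11).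

Three steps most likely to fail:

Step 15, together with the hydrazone formation that feeds it. Ketone 20 has two ortho substituents, so the hydrazone may form slowly and the twisted carbene may insert poorly. The fallback sets out from 20 and comes back at 24. It is an anionic aldol-type cyclisation: the phosphazene base P4-t-Bu (benzene, 120 °C) deprotonates the OCH2Ar1 group of 20, the carbanion adds to the ketone and water is lost, giving 6-BnO-4-bromo-2-Ar1-3-Q-1-benzofuran F1. Ionic hydrogenation (Et3SiH, CF3CO2H, CH2Cl2, 0 °C) then gives the trans-dihydrobenzofuran as two diastereomers, 24 and (2R,3R)-6-BnO-4-bromo-2-Ar1-3-Q-DHB F2. These are separable by chromatography because unit Q is enantiopure, and the route continues from 24. The cost is loss of catalyst control at this unit (about half the material).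

Step 22. Palladium enolate arylation of a γ-lactone can give ring opening, diarylation or no reaction with so hindered a substrate. The fallback sets out from 34 and comes back at 35, and reverses the polarity of the α-carbon. The enolate of 34 (LiN(SiMe3)2, THF, −78 °C) is brominated with N-bromosuccinimide to (4S,5R)-3-bromo-5-Ar1-4-W-oxolan-2-one F3 (C-3 epimers). F3 is coupled with commercial 3,5-bis(benzyloxy)phenylboronic acid in a nickel-catalysed Suzuki reaction of the α-bromo ester type (Ni(PPh3)4, K3PO4, toluene, 80 °C) to give 35.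

Step 23. The kinetic protonation must beat equilibration to the trans lactone, and the 1,3-related aryl on C-5 partly shields the face that has to be protonated. The fallback sets out from 35 and comes back at 42, and sets C-3 on a cyclic enol ether instead. One equivalent of Grignard reagent 39 (THF, −78 °C) converts 35 into the hemiketal (3S,4S,5R)-3-Ar2-2,5-bis(Ar1)-4-W-oxolan-2-ol F4. Dehydration (p-TsOH cat., benzene, 4 Å MS, rt) gives (2R,3R)-4-Ar2-2,5-bis(Ar1)-3-W-2,3-dihydrofuran F5. Ionic hydrogenation (Et3SiH, CF3CO2H, CH2Cl2, −78 °C) protonates C-4 anti to W and delivers hydride to C-5 anti to the new C-4 aryl, giving (2R,3S,4R,5R)-4-Ar2-2,5-bis(Ar1)-3-W-oxolane F6, the C-5 epimer of 42. BF3·OEt2 (CH2Cl2, −20 °C) then epimerises the benzylic C-5 through the 4-benzyloxybenzyl cation to the isomer with the C-5 aryl trans to the C-4 aryl, which is 42. This last equilibration is the weak point of the fallback, since the thermodynamic preference at that centre is not certain.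

Further compounds
F1 | step 15 | 6-BnO-4-bromo-2-Ar1-3-Q-1-benzofuran | c9ccccc9COc1ccc(cc1)-c1oc2cc(OCc9ccccc9)cc(Br)c2c1-c1cc(OCc9ccccc9)c2c(c1)[C@@H](c7cc(OCc9ccccc9)cc(OCc9ccccc9)c7)[C@H](c7ccc(OCc9ccccc9)cc7)O2
F2 | step 15 | (2R,3R)-6-BnO-4-bromo-2-Ar1-3-Q-DHB | c9ccccc9COc1ccc([C@@H]2Oc3cc(OCc9ccccc9)cc(Br)c3[C@H]2c2cc(OCc9ccccc9)c3c(c2)[C@@H](c7cc(OCc9ccccc9)cc(OCc9ccccc9)c7)[C@H](c7ccc(OCc9ccccc9)cc7)O3)cc1
F3 | step 22 | (4S,5R)-3-bromo-5-Ar1-4-W-oxolan-2-one (C-3 epimers) | c9ccccc9COc1ccc([C@H]2Oc3cc(OCc9ccccc9)cc([C@@H]4C(Br)C(=O)O[C@H]4c7ccc(OCc9ccccc9)cc7)c3[C@@H]2c2cc(OCc9ccccc9)c3c(c2)[C@@H](c7cc(OCc9ccccc9)cc(OCc9ccccc9)c7)[C@H](c7ccc(OCc9ccccc9)cc7)O3)cc1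
F4 | step 23 | (3S,4S,5R)-3-Ar2-2,5-bis(Ar1)-4-W-oxolan-2-ol (anomers) | c9ccccc9COc1ccc([C@H]2Oc3cc(OCc9ccccc9)cc([C@@H]4[C@@H](c7cc(OCc9ccccc9)cc(OCc9ccccc9)c7)C(O)(c7ccc(OCc9ccccc9)cc7)O[C@H]4c7ccc(OCc9ccccc9)cc7)c3[C@@H]2c2cc(OCc9ccccc9)c3c(c2)[C@@H](c7cc(OCc9ccccc9)cc(OCc9ccccc9)c7)[C@H](c7ccc(OCc9ccccc9)cc7)O3)cc1
F5 | step 23 | (2R,3R)-4-Ar2-2,5-bis(Ar1)-3-W-2,3-dihydrofuran | c9ccccc9COc1ccc([C@H]2Oc3cc(OCc9ccccc9)cc([C@@H]4C(c7cc(OCc9ccccc9)cc(OCc9ccccc9)c7)=C(c7ccc(OCc9ccccc9)cc7)O[C@H]4c7ccc(OCc9ccccc9)cc7)c3[C@@H]2c2cc(OCc9ccccc9)c3c(c2)[C@@H](c7cc(OCc9ccccc9)cc(OCc9ccccc9)c7)[C@H](c7ccc(OCc9ccccc9)cc7)O3)cc1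
F6 | step 23 | (2R,3S,4R,5R)-4-Ar2-2,5-bis(Ar1)-3-W-oxolane | c9ccccc9COc1ccc([C@H]2Oc3cc(OCc9ccccc9)cc([C@@H]4[C@H](c7cc(OCc9ccccc9)cc(OCc9ccccc9)c7)[C@H](c7ccc(OCc9ccccc9)cc7)O[C@H]4c7ccc(OCc9ccccc9)cc7)c3[C@@H]2c2cc(OCc9ccccc9)c3c(c2)[C@@H](c7cc(OCc9ccccc9)cc(OCc9ccccc9)c7)[C@H](c7ccc(OCc9ccccc9)cc7)O3)cc1
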